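The side chains on C3 and C5 of the benzene ring end in the same unit: an E-trisubstituted C2=C3 alkene whose C3 methyl group neighbours a hydroxylated C4. That unit is what anti addition of H and CH3 across a propargylic alcohol (C2≡C3–C4–OH) would leave, so everything rests on cutting both C3–CH3 bonds. One operation, hydroxyl-directed trans-hydrostannation of two alkynes with methyl-Stille coupling in the same flask, sets both alkene geometries and both methyl groups. Its substrate is a diyne diol methyl ester, assembled from a bis(bromomethyl)anisole ester, propargyl alcohol and an (R)-alkynol obtained by ynone transfer hydrogenation.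

Key step: step 9

Assumption: CIP analysis of the target gives 2E in both chains and 4R at the carbinol. Because an sp or sp2 carbon outranks the C5 methylene in either case, the centre keeps the descriptor R from the alkynol stage to the target.

Step 1
Reactants: 1 4-hydroxy-3,5-dimethylbenzoic acid; 2 iodomethane
Product: 3 methyl 4-methoxy-3,5-dimethylbenzoate
Conditions: MeI (3 equiv), K2CO3 (3 equiv), DMF, 50 °C
Reagents that add atoms: iodomethane (2), CI
Why: Double SN2 O-methylation (ester formation from the carboxylate and Williamson etherification of the phenoxide) in one pot; the small electrophile and gentle warming should overcome the two flanking methyl groups.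

Step 2
Reactants: 3 methyl 4-methoxy-3,5-dimethylbenzoate
Product: 4 methyl 3,5-bis(bromomethyl)-4-methoxybenzoate
Conditions: NBS (2.1 equiv), AIBN (5 mol%), PhCF3, 85 °C
Reagents that add atoms: N-bromosuccinimide, O=C1CCC(=O)N1Br
Why: Wohl–Ziegler radical bromination; the two equivalent benzylic methyl groups carry the only easily abstracted hydrogens, and the free ring positions (ortho to the ester, meta to the methoxy group) resist ionic bromination.

Step 3
Reactants: 5 4-methylpent-3-enoic acid
Product: 7 N-methoxy-N,4-dimethylpent-3-enamide, via acyl imidazole 6 (not isolated)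
Conditions: CDI (1.1 equiv), CH2Cl2, 0 °C to rt; then MeNHOMe·HCl (1.2 equiv), rt
Reagents that add atoms: N,O-dimethylhydroxylamine hydrochloride, CNOC.Cl
Why: Amide formation through the acyl imidazole under near-neutral conditions, which should avoid the ketene formation or double-bond migration that an acid chloride and amine base could cause.

Step 4
Reactants: 7 N-methoxy-N,4-dimethylpent-3-enamide; 8 trimethylsilylacetylene
Product: 11 6-methyl-1-(trimethylsilyl)hept-5-en-1-yn-3-one, via lithium (trimethylsilyl)acetylide 9 (not isolated), via lithium hemiaminal alkoxide 10 (not isolated)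
Conditions: 8 (1.3 equiv), n-BuLi (1.25 equiv), THF, −78 °C; then 7, −78 to −20 °C; cold aq. NH4Cl
Reagents that add atoms: none
Why: Weinreb ketone synthesis; the acetylide should add only once because the chelated adduct 10 persists until the cold, mildly acidic quench, which also keeps the β,γ-unsaturated ynone away from base.

Step 5
Reactants: 11 6-methyl-1-(trimethylsilyl)hept-5-en-1-yn-3-one
Product: 12 (3R)-6-methyl-1-(trimethylsilyl)hept-5-en-1-yn-3-ol
Conditions: Ru[(R,R)-TsNCHPhCHPhNH](p-cymene) (1 mol%, base-free amido complex), iPrOH, rt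
Reagents that add atoms: none
Why: Noyori asymmetric transfer hydrogenation of an ynone; in the outer-sphere hydride/proton transfer the alkynyl group takes the place of the aryl group of an aryl ketone, so the (R,R)-catalyst should give the (R)-carbinol without touching alkyne or alkene (configuration to be confirmed by chiral HPLC and MTPA ester analysis).

Step 6
Reactants: 12 (3R)-6-methyl-1-(trimethylsilyl)hept-5-en-1-yn-3-ol
Product: 13 (3R)-6-methylhept-5-en-1-yn-3-ol
Conditions: K2CO3 (0.2 equiv), MeOH, 0 °C to rt; careful concentration (volatile)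
Reagents that add atoms: none
Why: Base-catalysed methanolysis of the alkynyl C–Si bond (protodesilylation); the carbinol C–H is not acidic, so the stereocentre should be unaffected.

Step 7
Reactants: 4 methyl 3,5-bis(bromomethyl)-4-methoxybenzoate (3 equiv); 14 propargyl alcohol (1 equiv, limiting)
Product: 15 methyl 3-(bromomethyl)-5-(4-hydroxybut-2-yn-1-yl)-4-methoxybenzoate
Conditions: CuBr·SMe2 (30 mol%), Cs2CO3 (1.2 equiv), MeCN, rt, slow addition of 14; excess 4 recovered by chromatography
Reagents that add atoms: none
Why: Copper acetylide sp–sp3 substitution at a benzylic bromide; excess of the cheap dibromide should favour monosubstitution, and unreacted, mono- and doubly coupled materials differ by one hydroxyl group each and should separate easily, while the iodide-free copper source keeps the remaining halide a bromide.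

Step 8
Reactants: 15 methyl 3-(bromomethyl)-5-(4-hydroxybut-2-yn-1-yl)-4-methoxybenzoate; 13 (3R)-6-methylhept-5-en-1-yn-3-ol (1.2 equiv)
Product: 16 methyl 3-(4-hydroxybut-2-yn-1-yl)-5-[(4R)-4-hydroxy-7-methyloct-6-en-2-yn-1-yl]-4-methoxybenzoate
Conditions: CuBr·SMe2 (30 mol%), Cs2CO3 (1.5 equiv), MeCN, rt
Reagents that add atoms: none
Why: The same copper acetylide substitution, now at the single remaining benzylic bromide so that no statistics apply; the mild carbonate base should leave the (R)-carbinol and the ArCH2–C≡C methylenes (meta to the ester, so only weakly acidic) untouched.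

Step 9
Reactants: 16 methyl 3-(4-hydroxybut-2-yn-1-yl)-5-[(4R)-4-hydroxy-7-methyloct-6-en-2-yn-1-yl]-4-methoxybenzoate; 2 iodomethane
Product: 18 methyl 3-[(2E)-4-hydroxy-3-methylbut-2-en-1-yl]-5-[(2E,4R)-4-hydroxy-3,7-dimethylocta-2,6-dien-1-yl]-4-methoxybenzoate, via bis(alkenylstannane) 17 (not isolated)
Conditions: [Cp*RuCl]4 (5 mol%), Bu3SnH (2.4 equiv, slow addition), CH2Cl2, rt; evaporate; then Pd(PPh3)4 (10 mol%), Cu(O2CC4H3S) (copper thiophene-2-carboxylate, 3 equiv), [NBu4][Ph2PO2] (3.2 equiv), MeI (3.2 equiv), DMF, rt
Reagents that add atoms: iodomethane (2), CI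
Why: Each free propargylic OH donates a hydrogen bond to the chloride on the Cp*RuCl fragment, which orients the π-bound alkyne so that hydride from the coordinated Sn–H goes to the distal carbon C2 through a ruthenacyclopropene and tin ends up on the proximal carbon C3, anti to the new C–H bond. The resulting (Z)-α-stannyl allylic alcohols are methylated in the same flask by tin-to-copper exchange (tin trapped by the phosphinate), oxidative addition of MeI to zerovalent palladium, transmetallation and reductive elimination with retention of alkene geometry. The closest known reaction type is the ruthenium-catalysed hydroxyl-directed trans-hydrostannation of propargylic alcohols followed by copper-assisted methyl-Stille coupling of the alkenylstannane, here run at two sites of one molecule. No ring is closed and no stereocentre is created; C4 (R) is a spectator, and both E geometries follow from anti addition plus retention, which place each methyl cis to the benzylic carbon. The step needs proximal regiochemistry and trans addition at both alkynes, secured by the two unprotected hydroxyl groups; it must also spare the C6=C7 alkene, the ester and the ArCH2 groups, which the catalyst's preference for alkynes over trisubstituted alkenes and the neutral, base-free conditions should ensure.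

Step 10
Reactants: 18 methyl 3-[(2E)-4-hydroxy-3-methylbut-2-en-1-yl]-5-[(2E,4R)-4-hydroxy-3,7-dimethylocta-2,6-dien-1-yl]-4-methoxybenzoate
Product: 20 3-[(2E)-4-hydroxy-3-methylbut-2-en-1-yl]-5-[(2E,4R)-4-hydroxy-3,7-dimethylocta-2,6-dien-1-yl]-4-methoxybenzoic acid, via lithium carboxylate 19 (not isolated)
Conditions: LiOH·H2O (5 equiv), THF/MeOH/H2O, 40 °C; then 1 M HCl to pH 3–4, 0 °C
Reagents that add atoms: lithium hydroxide, [Li+].[OH-]
Why: BAc2 saponification of an unhindered methyl benzoate; the allylic alcohols and alkenes are inert to hydroxide, and brief cold acidification to pH 3–4 should not ionise the allylic carbinols.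

Compound list
1 | 4-hydroxy-3,5-dimethylbenzoic acid | Cc1cc(C(=O)O)cc(C)c1O | starting material
2 | iodomethane | CI | starting material
3 | methyl 4-methoxy-3,5-dimethylbenzoate | COC(=O)c1cc(C)c(OC)c(C)c1 | intermediate
4 | methyl 3,5-bis(bromomethyl)-4-methoxybenzoate | COC(=O)c1cc(CBr)c(OC)c(CBr)c1 | intermediate
5 | 4-methylpent-3-enoic acid | CC(C)=CCC(=O)O | starting material
6 | 1-(1H-imidazol-1-yl)-4-methylpent-3-en-1-one (acyl imidazole) | CC(C)=CCC(=O)n1ccnc1 | intermediate
7 | N-methoxy-N,4-dimethylpent-3-enamide | CON(C)C(=O)CC=C(C)C | intermediate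
8 | trimethylsilylacetylene | C#C[Si](C)(C)C | starting material
9 | lithium (trimethylsilyl)acetylide | [Li]C#C[Si](C)(C)C | intermediate
10 | lithium 3-[methoxy(methyl)amino]-6-methyl-1-(trimethylsilyl)hept-5-en-1-yn-3-olate (racemic hemiaminal alkoxide) | CON(C)C(O[Li])(CC=C(C)C)C#C[Si](C)(C)C | intermediate
11 | 6-methyl-1-(trimethylsilyl)hept-5-en-1-yn-3-one | CC(C)=CCC(=O)C#C[Si](C)(C)C | intermediate
12 | (3R)-6-methyl-1-(trimethylsilyl)hept-5-en-1-yn-3-ol | C[Si](C)(C)C#C[C@H](O)CC=C(C)C | intermediate
13 | (3R)-6-methylhept-5-en-1-yn-3-ol | C#C[C@H](O)CC=C(C)C | intermediate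
14 | propargyl alcohol (prop-2-yn-1-ol) | C#CCO | starting material
15 | methyl 3-(bromomethyl)-5-(4-hydroxybut-2-yn-1-yl)-4-methoxybenzoate | COC(=O)c1cc(CBr)c(OC)c(CC#CCO)c1 | intermediate
16 | methyl 3-(4-hydroxybut-2-yn-1-yl)-5-[(4R)-4-hydroxy-7-methyloct-6-en-2-yn-1-yl]-4-methoxybenzoate | COC(=O)c1cc(CC#CCO)c(OC)c(CC#C[C@H](O)CC=C(C)C)c1 | intermediate
17 | methyl 3-[(2Z)-4-hydroxy-3-(tributylstannyl)but-2-en-1-yl]-5-[(2Z,4R)-4-hydroxy-7-methyl-3-(tributylstannyl)octa-2,6-dien-1-yl]-4-methoxybenzoate | COC(=O)c1cc(C/C=C(\[Sn](CCCC)(CCCC)CCCC)CO)c(OC)c(C/C=C(\[Sn](CCCC)(CCCC)CCCC)[C@H](O)CC=C(C)C)c1 | intermediate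
18 | methyl 3-[(2E)-4-hydroxy-3-methylbut-2-en-1-yl]-5-[(2E,4R)-4-hydroxy-3,7-dimethylocta-2,6-dien-1-yl]-4-methoxybenzoate | COC(=O)c1cc(C/C=C(\C)CO)c(OC)c(C/C=C(\C)[C@H](O)CC=C(C)C)c1 | intermediate
19 | lithium 3-[(2E)-4-hydroxy-3-methylbut-2-en-1-yl]-5-[(2E,4R)-4-hydroxy-3,7-dimethylocta-2,6-dien-1-yl]-4-methoxybenzoate | [Li+].[O-]C(=O)c1cc(C/C=C(\C)CO)c(OC)c(C/C=C(\C)[C@H](O)CC=C(C)C)c1 | intermediate
20 | 3-[(2E)-4-hydroxy-3-methylbut-2-en-1-yl]-5-[(2E,4R)-4-hydroxy-3,7-dimethylocta-2,6-dien-1-yl]-4-methoxybenzoic acid (CNP0122795.1) | COc1c(C/C=C(\C)CO)cc(C(=O)O)cc1C/C=C(\C)[C@H](O)CC=C(C)C | target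

Total step count: 10. Longest linear sequence: 7 steps (steps 3, 4, 5, 6, 8, 9 and 10, from acid 5).

Steps most likely to fail

Step 9. Hydrostannation may stop short at one of the two alkynes, or protodestannation may compete with methyl transfer in the copper/palladium stage. Either would leave chains without the C3 methyl group that are hard to separate from the product. The fallback sets out from 17, this time isolated by rapid chromatography on triethylamine-deactivated silica. Iododestannation (I2, 2.05 equiv, CH2Cl2, −78 °C) should give, with retention, methyl 3-[(2Z)-4-hydroxy-3-iodobut-2-en-1-yl]-5-[(2Z,4R)-4-hydroxy-3-iodo-7-methylocta-2,6-dien-1-yl]-4-methoxybenzoate F1. A Negishi methylation (excess MeZnCl, Pd(PPh3)4, THF, rt) then forms the same two C3–CH3 bonds and returns to the route at 18.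

Step 7. Double alkynylation, O-benzylation of the free hydroxyl group by the benzylic bromide, or carbonate-induced propargyl-to-allene isomerisation may erode the mono-coupling. The fallback uses a preformed, O-protected alkynylzinc under base-free palladium catalysis; it sets out from 14 and 4. Silylation of 14 (TBSCl, imidazole, CH2Cl2) gives tert-butyldimethyl(prop-2-yn-1-yloxy)silane F2. Deprotonation (n-BuLi, THF, −78 °C) gives {3-[(tert-butyldimethylsilyl)oxy]prop-1-yn-1-yl}lithium F3, and ZnBr2 converts it into {3-[(tert-butyldimethylsilyl)oxy]prop-1-yn-1-yl}zinc bromide F4. Negishi coupling with excess 4 (PdCl2(DPEphos), THF, rt) should give methyl 3-(bromomethyl)-5-{4-[(tert-butyldimethylsilyl)oxy]but-2-yn-1-yl}-4-methoxybenzoate F5. Coupling of F5 with 13 under the conditions of step 8 gives methyl 3-{4-[(tert-butyldimethylsilyl)oxy]but-2-yn-1-yl}-5-[(4R)-4-hydroxy-7-methyloct-6-en-2-yn-1-yl]-4-methoxybenzoate F6. Desilylation (HF·pyridine, THF, 0 °C) returns to the route at 16.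

Step 5. Enantiocontrol may be incomplete, or the C5=C6 double bond may migrate into conjugation with the ketone before hydride transfer. The fallback replaces asymmetric catalysis by racemic reduction and enzymatic kinetic resolution; it sets out from 11. Luche reduction (NaBH4, CeCl3·7H2O, MeOH, −78 °C) gives rac-6-methyl-1-(trimethylsilyl)hept-5-en-1-yn-3-ol F7. Desilylation (K2CO3, MeOH) gives rac-6-methylhept-5-en-1-yn-3-ol F8. Acylation with immobilised Candida antarctica lipase B and vinyl acetate in hexane, run slightly past half conversion, should follow the empirical size rule for secondary alcohols (ethynyl as the small group). It should convert the (S)-enantiomer into (3S)-6-methylhept-5-en-1-yn-3-yl acetate F9 and leave the (R)-alcohol, so the route is rejoined at 13.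

Further compounds
F1 | step 9 | methyl 3-[(2Z)-4-hydroxy-3-iodobut-2-en-1-yl]-5-[(2Z,4R)-4-hydroxy-3-iodo-7-methylocta-2,6-dien-1-yl]-4-methoxybenzoate | COC(=O)c1cc(C/C=C(\I)CO)c(OC)c(C/C=C(\I)[C@H](O)CC=C(C)C)c1
F2 | step 7 | tert-butyldimethyl(prop-2-yn-1-yloxy)silane | C#CCO[Si](C)(C)C(C)(C)C
F3 | step 7 | {3-[(tert-butyldimethylsilyl)oxy]prop-1-yn-1-yl}lithium | [Li]C#CCO[Si](C)(C)C(C)(C)C
F4 | step 7 | {3-[(tert-butyldimethylsilyl)oxy]prop-1-yn-1-yl}zinc bromide | Br[Zn]C#CCO[Si](C)(C)C(C)(C)C
F5 | step 7 | methyl 3-(bromomethyl)-5-{4-[(tert-butyldimethylsilyl)oxy]but-2-yn-1-yl}-4-methoxybenzoate | COC(=O)c1cc(CBr)c(OC)c(CC#CCO[Si](C)(C)C(C)(C)C)c1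
F6 | step 7 | methyl 3-{4-[(tert-butyldimethylsilyl)oxy]but-2-yn-1-yl}-5-[(4R)-4-hydroxy-7-methyloct-6-en-2-yn-1-yl]-4-methoxybenzoate | COC(=O)c1cc(CC#CCO[Si](C)(C)C(C)(C)C)c(OC)c(CC#C[C@H](O)CC=C(C)C)c1
F7 | step 5 | rac-6-methyl-1-(trimethylsilyl)hept-5-en-1-yn-3-ol | C[Si](C)(C)C#CC(O)CC=C(C)C
F8 | step 5 | rac-6-methylhept-5-en-1-yn-3-ol | C#CC(O)CC=C(C)C
F9 | step 5 | (3S)-6-methylhept-5-en-1-yn-3-yl acetate | C#C[C@@H](OC(C)=O)CC=C(C)C
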